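The route rests on one idea; atoms carry elemanolide numbers: ring A is the cyclohexane C5–C10, ring B the γ-lactone O–C12–C11–C7–C6. Ring B is read as a carbinol carbon (C6), a two-carbon unit (C7–C11) and a one-carbon carbonyl (C12), fused trans to ring A, whose C5–C8 substituents are all equatorial. The acyclic enal 14 (C6 aldehyde, terminal C7=C11 alkene, stereocenters C5, C8 and C10 in the tether) is therefore closed by a Cp2Ti(PMe3)2-mediated hetero-Pauson–Khand reaction with CO, which forms C6–C7 and C11–C12 (then O–C12) in one operation, builds both rings and sets C6 and C7. A chiral-boron Ireland–Claisen rearrangement supplies C5 and C10; C11 methylation, C8 acylation and desilylation follow.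

Key step: step 10

Assumption: the (S,S) enantiomer of the diazaborolidine controller is written in step 7 and its facial preference on ester 10 is taken to lead to 12; should the sense be opposite, the (R,R) enantiomer of the same reagent is used.

Step 1
Reactants: 1 (2S)-2-ethenyloxirane
Product: 2 (3R)-hex-1-en-5-yn-3-ol
Conditions: LiC≡CH·H2NCH2CH2NH2, DMSO, 0 → 25 °C; then H2O
Reagents that add atoms: lithium acetylide–ethylenediamine complex, [Li]C#C.NCCN
Why: SN2 opening of the vinyl epoxide at its unsubstituted carbon by the hard acetylide in DMSO (no Lewis acid, so no allylic or SN2′ activation) should give the homopropargylic alcohol; the stereocenter (future C8) is not touched and only its descriptor changes.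

Step 2
Reactants: 2 (3R)-hex-1-en-5-yn-3-ol
Product: 3 triethyl{[(3R)-hex-1-en-5-yn-3-yl]oxy}silane
Conditions: Et3SiCl, imidazole, CH2Cl2, 0 °C
Reagents that add atoms: chlorotriethylsilane, CC[Si](Cl)(CC)CC
Why: Standard silylation of a secondary alcohol; the triethylsilyl ether is chosen because it can later be removed beside a tert-butyldiphenylsilyl ether.

Step 3
Reactants: 3 triethyl{[(3R)-hex-1-en-5-yn-3-yl]oxy}silane
Product: 5 (2E,5R)-3-methyl-5-(triethylsilyloxy)hepta-2,6-dien-1-ol, via alkenylalane 4 (not isolated)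
Conditions: AlMe3, Cp2ZrCl2 (cat.), CH2Cl2, 0 → 25 °C; then (CH2O)n, 0 → 25 °C; aq. KNaC4H4O6
Reagents that add atoms: trimethylaluminium, C[Al](C)C; formaldehyde (from paraformaldehyde), C=O
Why: Negishi zirconium-catalysed carboalumination adds methyl and aluminium syn across the terminal alkyne (methyl to the internal carbon), and the alkenylalane adds to formaldehyde with retention to give the (E)-trisubstituted allylic alcohol, while the monosubstituted alkene is inert under these conditions.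

Step 4
Reactants: 5 (2E,5R)-3-methyl-5-(triethylsilyloxy)hepta-2,6-dien-1-ol; 6 itaconic anhydride
Product: 7 2-methylidene-4-{[(2E,5R)-3-methyl-5-(triethylsilyloxy)hepta-2,6-dien-1-yl]oxy}-4-oxobutanoic acid
Conditions: toluene, 60 °C
Reagents that add atoms: none
Why: Alcoholysis of itaconic anhydride takes place at the non-conjugated, CH2-flanked carbonyl (the known regiochemistry), and the absence of base avoids isomerisation to the citraconate.

Step 5
Reactants: 7 2-methylidene-4-{[(2E,5R)-3-methyl-5-(triethylsilyloxy)hepta-2,6-dien-1-yl]oxy}-4-oxobutanoic acid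
Product: 9 (2E,5R)-3-methyl-5-(triethylsilyloxy)hepta-2,6-dien-1-yl 3-(hydroxymethyl)but-3-enoate, via mixed carbonic anhydride 8 (not isolated)
Conditions: i-BuOCOCl, N-methylmorpholine, THF, −15 °C; then NaBH4, H2O, −15 → 0 °C
Reagents that add atoms: none
Why: Mixed-anhydride activation followed by NaBH4 reduces only the activated conjugated acid to the allylic alcohol (future C15–OH), while the allyl ester and the silyl ether do not react at this temperature.

Step 6
Reactants: 9 (2E,5R)-3-methyl-5-(triethylsilyloxy)hepta-2,6-dien-1-yl 3-(hydroxymethyl)but-3-enoate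
Product: 10 (2E,5R)-3-methyl-5-(triethylsilyloxy)hepta-2,6-dien-1-yl 3-[(tert-butyldiphenylsilyloxy)methyl]but-3-enoate
Conditions: t-BuPh2SiCl, imidazole, CH2Cl2, 0 → 25 °C
Reagents that add atoms: tert-butyl(chloro)diphenylsilane, CC(C)(C)[Si](Cl)(c1ccccc1)c1ccccc1
Why: Silylation of the primary allylic alcohol stops lactonisation of the γ-hydroxy ester and installs a group that outlasts the later removal of the triethylsilyl ether.

Step 7
Reactants: 10 (2E,5R)-3-methyl-5-(triethylsilyloxy)hepta-2,6-dien-1-yl 3-[(tert-butyldiphenylsilyloxy)methyl]but-3-enoate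
Product: 12 (2S,3R,5R)-2-[3-(tert-butyldiphenylsilyloxy)prop-1-en-2-yl]-3-ethenyl-3-methyl-5-(triethylsilyloxy)hept-6-enoic acid, via boron ketene acetal 11 (not isolated)
Conditions: preformed (4S,5S)-2-bromo-4,5-diphenyl-1,3-bis[3,5-bis(trifluoromethyl)phenylsulfonyl]-1,3,2-diazaborolidine, Et3N, toluene/hexane, −78 °C; then 4 °C; H2O
Reagents that add atoms: none
Why: Enantioselective Ireland–Claisen rearrangement: soft enolisation by the chiral bromoborane and Et3N in toluene/hexane should give the E(O) boron ketene acetal 11, which rearranges through a chair transition state (C9 chain of the (E)-allyl unit equatorial, C10 methyl and the enolate substituent axial) to fix the C5/C10 relative configuration, while the C2-symmetric controller selects the enolate face and so the absolute configuration of both new stereocenters.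

Step 8
Reactants: 12 (2S,3R,5R)-2-[3-(tert-butyldiphenylsilyloxy)prop-1-en-2-yl]-3-ethenyl-3-methyl-5-(triethylsilyloxy)hept-6-enoic acid
Product: 13 (2S,3R,5R)-2-[3-(tert-butyldiphenylsilyloxy)prop-1-en-2-yl]-3-ethenyl-3-methyl-5-(triethylsilyloxy)hept-6-en-1-ol
Conditions: LiAlH4, Et2O, 0 → 25 °C; then H2O, aq. NaOH
Reagents that add atoms: none
Why: LiAlH4 reduces the hindered carboxylic acid to the primary alcohol without touching the isolated alkenes or the silyl ethers, and C5 is not epimerised.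

Step 9
Reactants: 13 (2S,3R,5R)-2-[3-(tert-butyldiphenylsilyloxy)prop-1-en-2-yl]-3-ethenyl-3-methyl-5-(triethylsilyloxy)hept-6-en-1-ol
Product: 14 (2S,3R,5R)-2-[3-(tert-butyldiphenylsilyloxy)prop-1-en-2-yl]-3-ethenyl-3-methyl-5-(triethylsilyloxy)hept-6-enal
Conditions: Dess–Martin periodinane, pyridine, CH2Cl2, 0 → 25 °C
Reagents that add atoms: none
Why: Buffered Dess–Martin oxidation gives the β,γ-unsaturated aldehyde under non-basic conditions, so the C5 stereocenter and the position of the double bond should be kept; the aldehyde is used at once.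

Step 10
Reactants: 14 (2S,3R,5R)-2-[3-(tert-butyldiphenylsilyloxy)prop-1-en-2-yl]-3-ethenyl-3-methyl-5-(triethylsilyloxy)hept-6-enal
Product: 17 (3aR,4R,6R,7S,7aS)-7-[3-(tert-butyldiphenylsilyloxy)prop-1-en-2-yl]-6-ethenyl-6-methyl-4-(triethylsilyloxy)hexahydro-1-benzofuran-2(3H)-one, via oxatitanacyclopentane 15 (not isolated), via acyl titanacycle 16 (not isolated)
Conditions: Cp2Ti(PMe3)2 (1.2 equiv), toluene, 25 °C; then CO (1 atm), 25 → 70 °C
Reagents that add atoms: carbon monoxide, [C-]#[O+]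
Why: Cp2Ti(PMe3)2 (divalent titanium) loses PMe3 and binds the C6 aldehyde of 14 as an η2 complex, the tethered terminal C7=C11 alkene inserts into its Ti–C6 bond to form C6–C7 and the oxatitanacyclopentane 15 (tetravalent titanium bound to O6 and C11), CO inserts into Ti–C11 to form C11–C12 (16), and reductive elimination closes O–C12, releasing 17 and Cp2Ti(CO)2. The closest known reaction type is the hetero-Pauson–Khand cyclocarbonylation of tethered enals and enones mediated by Cp2Ti(PMe3)2, used here in its stoichiometric form. Ring A closes by exo insertion of the terminal alkene (six-membered carbocycle, C6 onto the internal alkene carbon C7), and ring B is assembled as a formal [2+2+1] of C6=O, C7=C11 and CO. C6 and C7 are set in a chair-like insertion transition state in which the C5 side chain, the C8 silyloxy group and the C10 vinyl group are equatorial and the C10 methyl is axial; the aldehyde oxygen then sits equatorial (an axial oxygen would be syn-axial to the C10 methyl) and the alkene equatorial, which should give the trans ring fusion with H6 anti to H5 and H7 anti to H8. The step needs chemoselectivity among three alkenes, secured because only the C7 vinyl group can reach C6 through a six-membered ring (the C10 vinyl and the 2-propenyl group would give three- or four-membered rings), and it needs an unhindered alkene, which is why the alkene is kept terminal and the C11 methyl is added afterwards.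

Step 11
Reactants: 17 (3aR,4R,6R,7S,7aS)-7-[3-(tert-butyldiphenylsilyloxy)prop-1-en-2-yl]-6-ethenyl-6-methyl-4-(triethylsilyloxy)hexahydro-1-benzofuran-2(3H)-one
Product: 20 (3R,3aR,4R,6R,7S,7aS)-7-[3-(tert-butyldiphenylsilyloxy)prop-1-en-2-yl]-6-ethenyl-3,6-dimethyl-4-(triethylsilyloxy)hexahydro-1-benzofuran-2(3H)-one, via lithium enolate 18 (not isolated), via C11 epimer 19 (not isolated)
Conditions: LiN(i-Pr)2, THF, −78 °C; MeI, −78 → −20 °C; concentrate; then KOt-Bu (cat.), t-BuOH/THF, 25 °C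
Reagents that add atoms: iodomethane, CI
Why: Alkylation of the lithium enolate 18 with MeI should place the methyl mainly anti to the axial H7 (epimer 19), and since C11 stays enolisable, catalytic KOt-Bu then equilibrates it to 20, the more stable epimer with a pseudo-equatorial methyl cis to H7.

Step 12
Reactants: 20 (3R,3aR,4R,6R,7S,7aS)-7-[3-(tert-butyldiphenylsilyloxy)prop-1-en-2-yl]-6-ethenyl-3,6-dimethyl-4-(triethylsilyloxy)hexahydro-1-benzofuran-2(3H)-one
Product: 21 (3R,3aS,4R,6R,7S,7aS)-7-[3-(tert-butyldiphenylsilyloxy)prop-1-en-2-yl]-6-ethenyl-4-hydroxy-3,6-dimethylhexahydro-1-benzofuran-2(3H)-one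
Conditions: PPTS, MeOH/CH2Cl2, 0 → 25 °C
Reagents that add atoms: none
Why: Mild acidic methanolysis cleaves the secondary triethylsilyl ether much faster than the primary tert-butyldiphenylsilyl ether, and the lactone and C11 are not affected by the weak acid.

Step 13
Reactants: 22 2-(tert-butyldimethylsilyloxy)acetaldehyde; 23 1,1,1,3,3,3-hexafluoropropan-2-yl prop-2-enoate
Product: 24 1,1,1,3,3,3-hexafluoropropan-2-yl (3S)-4-(tert-butyldimethylsilyloxy)-3-hydroxy-2-methylidenebutanoate
Conditions: β-isocupreidine (10 mol %), DMF, −55 °C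
Reagents that add atoms: none
Why: Asymmetric Morita–Baylis–Hillman reaction in which the quinuclidine nitrogen of β-isocupreidine adds to the activated acrylate and the phenolic OH of the catalyst organises the aldol step; the spatial arrangement known for aliphatic aldehydes corresponds to (S) here because of the CH2O substituent and sets C3′.

Step 14
Reactants: 24 1,1,1,3,3,3-hexafluoropropan-2-yl (3S)-4-(tert-butyldimethylsilyloxy)-3-hydroxy-2-methylidenebutanoate
Product: 25 1,1,1,3,3,3-hexafluoropropan-2-yl (3S)-3,4-bis(tert-butyldimethylsilyloxy)-2-methylidenebutanoate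
Conditions: t-BuMe2SiOTf, 2,6-lutidine, CH2Cl2, −78 → 0 °C
Reagents that add atoms: tert-butyldimethylsilyl trifluoromethanesulfonate, CC(C)(C)[Si](C)(C)OS(=O)(=O)C(F)(F)F
Why: Silyl triflate with a hindered base silylates the secondary allylic alcohol quickly at low temperature, which avoids retro-aldol cleavage or elimination of the adduct.

Step 15
Reactants: 25 1,1,1,3,3,3-hexafluoropropan-2-yl (3S)-3,4-bis(tert-butyldimethylsilyloxy)-2-methylidenebutanoate
Product: 26 (3S)-3,4-bis(tert-butyldimethylsilyloxy)-2-methylidenebutanoic acid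
Conditions: LiOH, THF/H2O, 0 °C; then 1 M HCl to pH 3
Reagents that add atoms: lithium hydroxide, [Li+].[OH-]
Why: The activated hexafluoroisopropyl ester is hydrolysed at 0 °C faster than hydroxide can add to the α-substituted acrylate, and C3′ carries no acidic hydrogen that could epimerise.

Step 16
Reactants: 26 (3S)-3,4-bis(tert-butyldimethylsilyloxy)-2-methylidenebutanoic acid; 21 (3R,3aS,4R,6R,7S,7aS)-7-[3-(tert-butyldiphenylsilyloxy)prop-1-en-2-yl]-6-ethenyl-4-hydroxy-3,6-dimethylhexahydro-1-benzofuran-2(3H)-one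
Product: 28 (3R,3aS,4R,6R,7S,7aS)-7-[3-(tert-butyldiphenylsilyloxy)prop-1-en-2-yl]-6-ethenyl-3,6-dimethyl-2-oxooctahydro-1-benzofuran-4-yl (3S)-3,4-bis(tert-butyldimethylsilyloxy)-2-methylidenebutanoate, via mixed trichlorobenzoic anhydride 27 (not isolated)
Conditions: 2,4,6-Cl3C6H2COCl, Et3N, toluene, 25 °C; then 21, DMAP, 25 °C
Reagents that add atoms: none
Why: Yamaguchi esterification: the mixed anhydride 27 transfers the acryloyl group through DMAP to the hindered equatorial C8 hydroxyl, and no stereocenter is involved.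

Step 17
Reactants: 28 (3R,3aS,4R,6R,7S,7aS)-7-[3-(tert-butyldiphenylsilyloxy)prop-1-en-2-yl]-6-ethenyl-3,6-dimethyl-2-oxooctahydro-1-benzofuran-4-yl (3S)-3,4-bis(tert-butyldimethylsilyloxy)-2-methylidenebutanoate
Product: 29 (3R,3aS,4R,6R,7S,7aS)-6-ethenyl-7-(3-hydroxyprop-1-en-2-yl)-3,6-dimethyl-2-oxooctahydro-1-benzofuran-4-yl (3S)-3,4-dihydroxy-2-methylidenebutanoate
Conditions: HF·pyridine, pyridine/THF, 0 → 25 °C
Reagents that add atoms: none
Why: Fluoride cleaves all three silyl ethers in one operation under weakly acidic buffered conditions, which should avoid base-induced lactonisation of the freed side-chain diol onto its own ester and translactonisation of ring B.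

Compound list
1 | (2S)-2-ethenyloxirane | C=C[C@H]1CO1 | starting material
2 | (3R)-hex-1-en-5-yn-3-ol | C#CC[C@@H](O)C=C | intermediate
3 | triethyl{[(3R)-hex-1-en-5-yn-3-yl]oxy}silane | C#CC[C@@H](O[Si](CC)(CC)CC)C=C | intermediate
4 | dimethyl[(1E,4R)-2-methyl-4-(triethylsilyloxy)hexa-1,5-dien-1-yl]alumane (not isolated) | C[Al](C)/C=C(\C)C[C@@H](O[Si](CC)(CC)CC)C=C | intermediate
5 | (2E,5R)-3-methyl-5-(triethylsilyloxy)hepta-2,6-dien-1-ol | OC/C=C(\C)C[C@@H](O[Si](CC)(CC)CC)C=C | intermediate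
6 | itaconic anhydride (3-methylideneoxolane-2,5-dione) | C=C1CC(=O)OC1=O | starting material
7 | 2-methylidene-4-{[(2E,5R)-3-methyl-5-(triethylsilyloxy)hepta-2,6-dien-1-yl]oxy}-4-oxobutanoic acid | OC(=O)C(=C)CC(=O)OC/C=C(\C)C[C@@H](O[Si](CC)(CC)CC)C=C | intermediate
8 | mixed isobutyl carbonic anhydride of 7 (not isolated) | CC(C)COC(=O)OC(=O)C(=C)CC(=O)OC/C=C(\C)C[C@@H](O[Si](CC)(CC)CC)C=C | intermediate
9 | (2E,5R)-3-methyl-5-(triethylsilyloxy)hepta-2,6-dien-1-yl 3-(hydroxymethyl)but-3-enoate | OCC(=C)CC(=O)OC/C=C(\C)C[C@@H](O[Si](CC)(CC)CC)C=C | intermediate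
10 | (2E,5R)-3-methyl-5-(triethylsilyloxy)hepta-2,6-dien-1-yl 3-[(tert-butyldiphenylsilyloxy)methyl]but-3-enoate | C=C(CO[Si](c1ccccc1)(c1ccccc1)C(C)(C)C)CC(=O)OC/C=C(\C)C[C@@H](O[Si](CC)(CC)CC)C=C | intermediate
11 | E(O) boron ketene acetal of 10 with the (S,S)-diazaborolidine (2-propenyl substituent cis to the allyloxy oxygen; not isolated) | C=C(CO[Si](c1ccccc1)(c1ccccc1)C(C)(C)C)/C=C(\OC/C=C(\C)C[C@@H](O[Si](CC)(CC)CC)C=C)OB1N(S(=O)(=O)c2cc(cc(c2)C(F)(F)F)C(F)(F)F)[C@@H](c2ccccc2)[C@H](c2ccccc2)N1S(=O)(=O)c1cc(cc(c1)C(F)(F)F)C(F)(F)F | intermediate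
12 | (2S,3R,5R)-2-[3-(tert-butyldiphenylsilyloxy)prop-1-en-2-yl]-3-ethenyl-3-methyl-5-(triethylsilyloxy)hept-6-enoic acid | C=C[C@@](C)(C[C@@H](O[Si](CC)(CC)CC)C=C)[C@H](C(=O)O)C(=C)CO[Si](c1ccccc1)(c1ccccc1)C(C)(C)C | intermediate
13 | (2S,3R,5R)-2-[3-(tert-butyldiphenylsilyloxy)prop-1-en-2-yl]-3-ethenyl-3-methyl-5-(triethylsilyloxy)hept-6-en-1-ol | C=C[C@@](C)(C[C@@H](O[Si](CC)(CC)CC)C=C)[C@H](CO)C(=C)CO[Si](c1ccccc1)(c1ccccc1)C(C)(C)C | intermediate
14 | (2S,3R,5R)-2-[3-(tert-butyldiphenylsilyloxy)prop-1-en-2-yl]-3-ethenyl-3-methyl-5-(triethylsilyloxy)hept-6-enal | C=C[C@@](C)(C[C@@H](O[Si](CC)(CC)CC)C=C)[C@H](C=O)C(=C)CO[Si](c1ccccc1)(c1ccccc1)C(C)(C)C | intermediate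
15 | trans-fused oxatitanacyclopentane from 14, Cp2Ti bound to O6 and C11 (cyclopentadienyl rings drawn σ-bonded in the SMILES; not isolated) | C=C[C@@]1(C)C[C@@H](O[Si](CC)(CC)CC)[C@H]2[C@@H](O[Ti](C3C=CC=C3)(C3C=CC=C3)C2)[C@@H]1C(=C)CO[Si](c1ccccc1)(c1ccccc1)C(C)(C)C | intermediate
16 | acyl titanacycle after CO insertion into Ti–C11 (cyclopentadienyl rings drawn σ-bonded in the SMILES; not isolated) | C=C[C@@]1(C)C[C@@H](O[Si](CC)(CC)CC)[C@H]2[C@@H](O[Ti](C3C=CC=C3)(C3C=CC=C3)C(=O)C2)[C@@H]1C(=C)CO[Si](c1ccccc1)(c1ccccc1)C(C)(C)C | intermediate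
17 | (3aR,4R,6R,7S,7aS)-7-[3-(tert-butyldiphenylsilyloxy)prop-1-en-2-yl]-6-ethenyl-6-methyl-4-(triethylsilyloxy)hexahydro-1-benzofuran-2(3H)-one | C=C[C@@]1(C)C[C@@H](O[Si](CC)(CC)CC)[C@H]2[C@@H](OC(=O)C2)[C@@H]1C(=C)CO[Si](c1ccccc1)(c1ccccc1)C(C)(C)C | intermediate
18 | lithium enolate of 17 (not isolated) | C=C[C@@]1(C)C[C@@H](O[Si](CC)(CC)CC)[C@H]2[C@@H](OC(O[Li])=C2)[C@@H]1C(=C)CO[Si](c1ccccc1)(c1ccccc1)C(C)(C)C | intermediate
19 | (3S,3aR,4R,6R,7S,7aS)-7-[3-(tert-butyldiphenylsilyloxy)prop-1-en-2-yl]-6-ethenyl-3,6-dimethyl-4-(triethylsilyloxy)hexahydro-1-benzofuran-2(3H)-one (C11 epimer; not isolated) | C=C[C@@]1(C)C[C@@H](O[Si](CC)(CC)CC)[C@H]2[C@@H](OC(=O)[C@H]2C)[C@@H]1C(=C)CO[Si](c1ccccc1)(c1ccccc1)C(C)(C)C | intermediate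
20 | (3R,3aR,4R,6R,7S,7aS)-7-[3-(tert-butyldiphenylsilyloxy)prop-1-en-2-yl]-6-ethenyl-3,6-dimethyl-4-(triethylsilyloxy)hexahydro-1-benzofuran-2(3H)-one | C=C[C@@]1(C)C[C@@H](O[Si](CC)(CC)CC)[C@H]2[C@@H](OC(=O)[C@@H]2C)[C@@H]1C(=C)CO[Si](c1ccccc1)(c1ccccc1)C(C)(C)C | intermediate
21 | (3R,3aS,4R,6R,7S,7aS)-7-[3-(tert-butyldiphenylsilyloxy)prop-1-en-2-yl]-6-ethenyl-4-hydroxy-3,6-dimethylhexahydro-1-benzofuran-2(3H)-one | C=C[C@@]1(C)C[C@@H](O)[C@H]2[C@@H](OC(=O)[C@@H]2C)[C@@H]1C(=C)CO[Si](c1ccccc1)(c1ccccc1)C(C)(C)C | intermediate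
22 | 2-(tert-butyldimethylsilyloxy)acetaldehyde | O=CCO[Si](C)(C)C(C)(C)C | starting material
23 | 1,1,1,3,3,3-hexafluoropropan-2-yl prop-2-enoate | C=CC(=O)OC(C(F)(F)F)C(F)(F)F | starting material
24 | 1,1,1,3,3,3-hexafluoropropan-2-yl (3S)-4-(tert-butyldimethylsilyloxy)-3-hydroxy-2-methylidenebutanoate | C=C(C(=O)OC(C(F)(F)F)C(F)(F)F)[C@H](O)CO[Si](C)(C)C(C)(C)C | intermediate
25 | 1,1,1,3,3,3-hexafluoropropan-2-yl (3S)-3,4-bis(tert-butyldimethylsilyloxy)-2-methylidenebutanoate | C=C(C(=O)OC(C(F)(F)F)C(F)(F)F)[C@H](O[Si](C)(C)C(C)(C)C)CO[Si](C)(C)C(C)(C)C | intermediate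
26 | (3S)-3,4-bis(tert-butyldimethylsilyloxy)-2-methylidenebutanoic acid | C=C(C(=O)O)[C@H](O[Si](C)(C)C(C)(C)C)CO[Si](C)(C)C(C)(C)C | intermediate
27 | mixed 2,4,6-trichlorobenzoic anhydride of 26 (not isolated) | C=C(C(=O)OC(=O)c1c(Cl)cc(Cl)cc1Cl)[C@H](O[Si](C)(C)C(C)(C)C)CO[Si](C)(C)C(C)(C)C | intermediate
28 | (3R,3aS,4R,6R,7S,7aS)-7-[3-(tert-butyldiphenylsilyloxy)prop-1-en-2-yl]-6-ethenyl-3,6-dimethyl-2-oxooctahydro-1-benzofuran-4-yl (3S)-3,4-bis(tert-butyldimethylsilyloxy)-2-methylidenebutanoate | C=C[C@@]1(C)C[C@@H](OC(=O)C(=C)[C@H](O[Si](C)(C)C(C)(C)C)CO[Si](C)(C)C(C)(C)C)[C@H]2[C@@H](OC(=O)[C@@H]2C)[C@@H]1C(=C)CO[Si](c1ccccc1)(c1ccccc1)C(C)(C)C | intermediate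
29 | (3R,3aS,4R,6R,7S,7aS)-6-ethenyl-7-(3-hydroxyprop-1-en-2-yl)-3,6-dimethyl-2-oxooctahydro-1-benzofuran-4-yl (3S)-3,4-dihydroxy-2-methylidenebutanoate | C=C[C@@]1(C)C[C@@H](OC(=O)C(=C)[C@H](O)CO)[C@H]2[C@@H](OC(=O)[C@@H]2C)[C@@H]1C(=C)CO | target

Total step count: 17. Longest linear sequence: 14 steps (steps 1–12, 16 and 17); steps 13–15 make the side-chain acid.

Steps most likely to fail

Step 10. The tethered alkene may fail to insert into the crowded η2-aldehyde complex of titanium, because the aldehyde is α-branched and sits beside the quaternary C10. Pinacol-type coupling, or migration of the β,γ-double bond of 14 into conjugation under the basic phosphine, could then take over. The fallback sets out from 14 and comes back at 17. Cross-metathesis of the C7 vinyl group of 14 with methyl acrylate (second-generation Hoveyda–Grubbs catalyst, (H2IMes)Cl2Ru(=CH-C6H4-2-OiPr), CH2Cl2, 40 °C; the neopentyl C10 vinyl and the 2-propenyl group react far more slowly) would give methyl (2E,4R,6R,7S)-7-[3-(tert-butyldiphenylsilyloxy)prop-1-en-2-yl]-6-ethenyl-6-methyl-8-oxo-4-(triethylsilyloxy)oct-2-enoate F1. Treatment with SmI2 (divalent samarium) in THF/MeOH at −78 °C then generates the ketyl radical of the C6 aldehyde, which adds 6-exo to C7 of the enoate through the same all-equatorial chair. The samarium enolate is protonated at C11 and the C6 alkoxide closes the lactone to 17. In this fallback C11 and C12 arrive together with the acrylate, so the C11–C12 bond is no longer made in the ring-forming step.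

Step 7. Soft enolisation of this heavily functionalised ester by the bromoborane may be incomplete, or the controller may exert weak facial control, which would erode the configuration at C5 and C10. The fallback sets out from 10 and comes back at 12. A lithium-enolate Ireland–Claisen rearrangement (LiN(i-Pr)2, Me3SiCl, THF, −78 → 25 °C) would give the E(O) trimethylsilyl ketene acetal of 10 F2, which rearranges through the same chair without facial control. This gives trimethylsilyl (2S,3R,5R)-2-[3-(tert-butyldiphenylsilyloxy)prop-1-en-2-yl]-3-ethenyl-3-methyl-5-(triethylsilyloxy)hept-6-enoate F3 and its (2R,3S,5R) isomer F4. Aqueous work-up hydrolyses them to 12 and to (2R,3S,5R)-2-[3-(tert-butyldiphenylsilyloxy)prop-1-en-2-yl]-3-ethenyl-3-methyl-5-(triethylsilyloxy)hept-6-enoic acid F5. The two acids are diastereomers because of the fixed C8 center and are separated by chromatography, at the cost of about half of the material.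

Step 11. The alkylation may show poor facial selectivity at C11, may over-alkylate, or the base equilibration may stall. The fallback sets out from 17 and comes back at 20. The enolate of 17 (LiN(i-Pr)2, THF, −78 °C) is trapped with dimethylmethyleneammonium iodide to give (3aR,4R,6R,7S,7aS)-7-[3-(tert-butyldiphenylsilyloxy)prop-1-en-2-yl]-3-[(dimethylamino)methyl]-6-ethenyl-6-methyl-4-(triethylsilyloxy)hexahydro-1-benzofuran-2(3H)-one F6. Quaternisation with MeI and elimination with NaHCO3 give (3aR,4R,6R,7S,7aS)-7-[3-(tert-butyldiphenylsilyloxy)prop-1-en-2-yl]-6-ethenyl-6-methyl-3-methylidene-4-(triethylsilyloxy)hexahydro-1-benzofuran-2(3H)-one F7. NaBH4 in MeOH at 0 °C then adds hydride to the exocyclic methylene carbon, and protonation of the resulting enolate anti to H7 (the usual course for trans-fused α-methylene lactones, and also the thermodynamic outcome) should give 20.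

Further compounds
F1 | step 10 | methyl (2E,4R,6R,7S)-7-[3-(tert-butyldiphenylsilyloxy)prop-1-en-2-yl]-6-ethenyl-6-methyl-8-oxo-4-(triethylsilyloxy)oct-2-enoate | C=C[C@@](C)(C[C@@H](O[Si](CC)(CC)CC)/C=C/C(=O)OC)[C@H](C=O)C(=C)CO[Si](c1ccccc1)(c1ccccc1)C(C)(C)C
F2 | step 7 | E(O) trimethylsilyl ketene acetal of 10 | C=C(CO[Si](c1ccccc1)(c1ccccc1)C(C)(C)C)/C=C(\OC/C=C(\C)C[C@@H](O[Si](CC)(CC)CC)C=C)O[Si](C)(C)C
F3 | step 7 | trimethylsilyl (2S,3R,5R)-2-[3-(tert-butyldiphenylsilyloxy)prop-1-en-2-yl]-3-ethenyl-3-methyl-5-(triethylsilyloxy)hept-6-enoate | C=C[C@@](C)(C[C@@H](O[Si](CC)(CC)CC)C=C)[C@H](C(=O)O[Si](C)(C)C)C(=C)CO[Si](c1ccccc1)(c1ccccc1)C(C)(C)C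
F4 | step 7 | trimethylsilyl (2R,3S,5R)-2-[3-(tert-butyldiphenylsilyloxy)prop-1-en-2-yl]-3-ethenyl-3-methyl-5-(triethylsilyloxy)hept-6-enoate | C=C[C@](C)(C[C@@H](O[Si](CC)(CC)CC)C=C)[C@@H](C(=O)O[Si](C)(C)C)C(=C)CO[Si](c1ccccc1)(c1ccccc1)C(C)(C)C
F5 | step 7 | (2R,3S,5R)-2-[3-(tert-butyldiphenylsilyloxy)prop-1-en-2-yl]-3-ethenyl-3-methyl-5-(triethylsilyloxy)hept-6-enoic acid | C=C[C@](C)(C[C@@H](O[Si](CC)(CC)CC)C=C)[C@@H](C(=O)O)C(=C)CO[Si](c1ccccc1)(c1ccccc1)C(C)(C)C
F6 | step 11 | (3aR,4R,6R,7S,7aS)-7-[3-(tert-butyldiphenylsilyloxy)prop-1-en-2-yl]-3-[(dimethylamino)methyl]-6-ethenyl-6-methyl-4-(triethylsilyloxy)hexahydro-1-benzofuran-2(3H)-one (C3 epimers) | C=C[C@@]1(C)C[C@@H](O[Si](CC)(CC)CC)[C@H]2[C@@H](OC(=O)C2CN(C)C)[C@@H]1C(=C)CO[Si](c1ccccc1)(c1ccccc1)C(C)(C)C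
F7 | step 11 | (3aR,4R,6R,7S,7aS)-7-[3-(tert-butyldiphenylsilyloxy)prop-1-en-2-yl]-6-ethenyl-6-methyl-3-methylidene-4-(triethylsilyloxy)hexahydro-1-benzofuran-2(3H)-one | C=C[C@@]1(C)C[C@@H](O[Si](CC)(CC)CC)[C@H]2[C@@H](OC(=O)C2=C)[C@@H]1C(=C)CO[Si](c1ccccc1)(c1ccccc1)C(C)(C)C
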